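**Retrosynthetic overview**
- Maackiaflavanone A ⇐ MOM removal and para-Claisen–Cope shift of a 5-O-prenyl group to C8 of an (S)-flavanone; the prenyl ether serves as the 5-OH protecting group until it migrates.
- Ring C (O1–C2 bond and the C2 stereocentre) ⇐ catalytic enantioselective oxa-Michael ring closure of a 2'-hydroxychalcone with a single free ortho-OH (key step).
- Chalcone ⇐ Claisen–Schmidt condensation of a mono-O-prenylated 2',6'-dihydroxy-4'-methoxyacetophenone with a MOM-protected chromene aldehyde.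
- Chromene aldehyde (ring B plus pyran ring) ⇐ propargyl-ether Claisen/electrocyclisation from 2,4-dihydroxybenzaldehyde.
- Ring order: benzene rings A and B are bought; the chromene pyran ring is made first, ring C last.

Assumption: 2',6'-dihydroxy-4'-methoxyacetophenone is bought as a catalogue compound.
Assumption: the facial sense of the new cyclisation is confirmed on the first run (chiral HPLC, CD); the catalyst enantiomer, from L- or D-tert-leucine, is chosen to deliver 10.
Catalyst note: BIMP-1 is the pre-formed thiourea–iminophosphorane ArNHC(=S)NH–CH(t-Bu)–CH2–N=P(C6H4-4-OMe)3 with Ar = 3,5-(CF3)2C6H3, made beforehand from the tert-leucine-derived azide and P(C6H4-4-OMe)3.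
Eu(fod)3 = tris(6,6,7,7,8,8,8-heptafluoro-2,2-dimethyloctane-3,5-dionato)europium.

**Route**

Step 1
Reactants: 1 2,4-dihydroxybenzaldehyde
Product: 2 2-hydroxy-4-[(2-methylbut-3-yn-2-yl)oxy]benzaldehyde
Conditions: 3-chloro-3-methylbut-1-yne (1.5 equiv), K2CO3 (2 equiv), CuI (5 mol%), MeCN, 60 °C
Reagents that add atoms: 3-chloro-3-methylbut-1-yne, CC(C)(Cl)C#C
Why: Copper-assisted Williamson-type O-propargylation; only the non-chelated, more acidic 4-OH reacts because the 2-OH is held in a hydrogen bond to the aldehyde.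

Step 2
Reactants: 2 2-hydroxy-4-[(2-methylbut-3-yn-2-yl)oxy]benzaldehyde
Product: 3 2-(methoxymethoxy)-4-[(2-methylbut-3-yn-2-yl)oxy]benzaldehyde
Conditions: NaH (1.2 equiv), MOMCl (1.3 equiv), DMF, 0 °C to rt
Reagents that add atoms: chloromethyl methyl ether (MOMCl), COCCl
Why: Williamson-type MOM acetal formation on the sodium phenoxide; the cap steers the regiochemistry of step 3 and protects this phenol through steps 5 and 6.

Step 3
Reactants: 3 2-(methoxymethoxy)-4-[(2-methylbut-3-yn-2-yl)oxy]benzaldehyde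
Product: 5 7-(methoxymethoxy)-2,2-dimethyl-2H-chromene-6-carbaldehyde, via ortho-allenylphenol 4 (not isolated)
Conditions: PhNEt2 (degassed), 190 °C, 3 h
Reagents that add atoms: none
Why: Aryl propargyl ether Claisen rearrangement ([3,3] shift, rearomatisation to 4, 1,5-H shift, 6π oxa-electrocyclisation); with the 2-OH capped there is no chelate-induced bond fixation toward C3, so the shift goes to the less hindered C5 para to the OMOM donor and gives the linear chromene (the minor angular isomer is removed by chromatography).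

Step 4
Reactants: 6 1-(2,6-dihydroxy-4-methoxyphenyl)ethan-1-one
Product: 7 1-[2-hydroxy-4-methoxy-6-(3-methylbut-2-en-1-yloxy)phenyl]ethan-1-one
Conditions: prenyl bromide (1.05 equiv), K2CO3 (1.1 equiv), acetone, reflux
Reagents that add atoms: prenyl bromide (1-bromo-3-methylbut-2-ene), CC(C)=CCBr
Why: Williamson etherification; the ketone is symmetric so either OH gives the same ether, and the remaining OH is deactivated by chelation to the carbonyl, which stops the reaction at the mono-ether.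

Step 5
Reactants: 7 1-[2-hydroxy-4-methoxy-6-(3-methylbut-2-en-1-yloxy)phenyl]ethan-1-one; 5 7-(methoxymethoxy)-2,2-dimethyl-2H-chromene-6-carbaldehyde
Product: 9 (2E)-1-[2-hydroxy-4-methoxy-6-(3-methylbut-2-en-1-yloxy)phenyl]-3-[7-(methoxymethoxy)-2,2-dimethyl-2H-chromen-6-yl]prop-2-en-1-one, via aldol adduct 8 (not isolated)
Conditions: KOH (50% aq.), EtOH, rt, 48 h; then AcOH to pH 6 at 0 °C
Reagents that add atoms: none
Why: Claisen–Schmidt aldol condensation with E1cB dehydration of 8 gives the E-enone; in strong base the product stays as the open chalcone phenoxide, and the MOM acetal, prenyl ether and chromene are base-stable.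

Step 6
Reactants: 9 (2E)-1-[2-hydroxy-4-methoxy-6-(3-methylbut-2-en-1-yloxy)phenyl]-3-[7-(methoxymethoxy)-2,2-dimethyl-2H-chromen-6-yl]prop-2-en-1-one
Product: 10 (2S)-7-methoxy-2-[7-(methoxymethoxy)-2,2-dimethyl-2H-chromen-6-yl]-5-(3-methylbut-2-en-1-yloxy)-2,3-dihydro-4H-chromen-4-one
Conditions: BIMP-1 (10 mol%, with the handedness chosen for the 2S product), toluene (0.1 M), −20 °C, 48 h; AcOH quench at −20 °C at about 95% conversion
Reagents that add atoms: none
Why: Proposed new method: enantioselective 6-endo-trig oxa-Michael cyclisation of an unactivated, electron-rich 2'-hydroxychalcone under bifunctional iminophosphorane catalysis. The superbasic P=N unit deprotonates the chelated 2'-OH, breaking the OH···O=C hydrogen bond that holds the phenol away from C-β, while the thiourea N–H groups bind the enone carbonyl in a chiral ion pair. The phenoxide adds to the Si face of C-β to set C2 as S, and the enolate is protonated by the P–N+H. The 6'-O-prenyl group twists the aroyl unit and speeds closure, and low temperature plus acid quench suppress the E1cB ring-opening that would racemise the product. The closest known reactions are iminophosphorane-catalysed oxa-Michael additions of alcohols to unsaturated esters and amides, and cinchona-thiourea cyclisation of chalcones activated by an α-alkoxycarbonyl group.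

Step 7
Reactants: 10 (2S)-7-methoxy-2-[7-(methoxymethoxy)-2,2-dimethyl-2H-chromen-6-yl]-5-(3-methylbut-2-en-1-yloxy)-2,3-dihydro-4H-chromen-4-one
Product: 13 maackiaflavanone A, via ortho-Claisen dienone 11 (not isolated), via MOM-protected 8-prenylflavanone 12 (not isolated)
Conditions: Eu(fod)3 (10 mol%), CHCl3, 60 °C, 18 h; then evaporate, 3 M HCl (aq)/MeOH, 40 °C, 2 h
Reagents that add atoms: none
Why: Eu(fod)3-catalysed aromatic Claisen shift of the prenyl ether to C6, then Cope shift to C8 (para-Claisen–Cope, driven by the crowding of the C6 quaternary group between C5=O and 7-OMe) and rearomatisation free the chelated 5-OH; acid methanolysis then removes the MOM acetal, C2 is not touched, and the C-prenyl group has no neighbouring free OH to cyclise onto.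

**Compound list**
1 | 2,4-dihydroxybenzaldehyde | O=Cc1ccc(O)cc1O | starting material
2 | 2-hydroxy-4-[(2-methylbut-3-yn-2-yl)oxy]benzaldehyde | O=Cc1ccc(OC(C)(C)C#C)cc1O | intermediate
3 | 2-(methoxymethoxy)-4-[(2-methylbut-3-yn-2-yl)oxy]benzaldehyde | O=Cc1ccc(OC(C)(C)C#C)cc1OCOC | intermediate
4 | 4-hydroxy-2-(methoxymethoxy)-5-(3-methylbuta-1,2-dien-1-yl)benzaldehyde (ortho-allenylphenol, not isolated) | O=Cc1cc(C=C=C(C)C)c(O)cc1OCOC | intermediate
5 | 7-(methoxymethoxy)-2,2-dimethyl-2H-chromene-6-carbaldehyde | O=Cc1cc2C=CC(C)(C)Oc2cc1OCOC | intermediate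
6 | 1-(2,6-dihydroxy-4-methoxyphenyl)ethan-1-one (2',6'-dihydroxy-4'-methoxyacetophenone) | CC(=O)c1c(O)cc(OC)cc1O | starting material
7 | 1-[2-hydroxy-4-methoxy-6-(3-methylbut-2-en-1-yloxy)phenyl]ethan-1-one | CC(=O)c1c(O)cc(OC)cc1OCC=C(C)C | intermediate
8 | 3-hydroxy-1-[2-hydroxy-4-methoxy-6-(3-methylbut-2-en-1-yloxy)phenyl]-3-[7-(methoxymethoxy)-2,2-dimethyl-2H-chromen-6-yl]propan-1-one (racemic aldol adduct, not isolated) | COc1cc(O)c(C(=O)CC(O)c2cc3C=CC(C)(C)Oc3cc2OCOC)c(OCC=C(C)C)c1 | intermediate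
9 | (2E)-1-[2-hydroxy-4-methoxy-6-(3-methylbut-2-en-1-yloxy)phenyl]-3-[7-(methoxymethoxy)-2,2-dimethyl-2H-chromen-6-yl]prop-2-en-1-one | COc1cc(O)c(C(=O)/C=C/c2cc3C=CC(C)(C)Oc3cc2OCOC)c(OCC=C(C)C)c1 | intermediate
10 | (2S)-7-methoxy-2-[7-(methoxymethoxy)-2,2-dimethyl-2H-chromen-6-yl]-5-(3-methylbut-2-en-1-yloxy)-2,3-dihydro-4H-chromen-4-one | COc1cc(OCC=C(C)C)c2c(c1)O[C@H](c1cc3c(cc1OCOC)OC(C)(C)C=C3)CC2=O | intermediate
11 | (2S)-7-methoxy-2-[7-(methoxymethoxy)-2,2-dimethyl-2H-chromen-6-yl]-6-(2-methylbut-3-en-2-yl)-2,3-dihydro-4H-chromene-4,5(6H)-dione (ortho-Claisen dienone, C6 undefined, not isolated) | O1[C@H](c3cc4c(cc3OCOC)OC(C)(C)C=C4)CC(=O)C2=C1C=C(OC)C(C(C)(C)C=C)C2=O | intermediate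
12 | (2S)-5-hydroxy-7-methoxy-2-[7-(methoxymethoxy)-2,2-dimethyl-2H-chromen-6-yl]-8-(3-methylbut-2-en-1-yl)-2,3-dihydro-4H-chromen-4-one (not isolated) | COc1cc(O)c2c(c1CC=C(C)C)O[C@H](c1cc3c(cc1OCOC)OC(C)(C)C=C3)CC2=O | intermediate
13 | maackiaflavanone A, (2S)-5-hydroxy-2-(7-hydroxy-2,2-dimethyl-2H-chromen-6-yl)-7-methoxy-8-(3-methylbut-2-en-1-yl)-2,3-dihydro-4H-chromen-4-one | COc1cc(O)c2c(c1CC=C(C)C)O[C@H](c1cc3c(cc1O)OC(C)(C)C=C3)CC2=O | target

**Step count**
Total steps: 7 (step 7 is one pot).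
Longest linear sequence: 6 (steps 1, 2, 3, 5, 6, 7).

**Three steps most likely to fail**

Step 6 (proposed new cyclisation). The risks are slow closure onto the electron-rich enone and loss of ee through reversible ring-opening. The fallback uses known chemistry and sets out from chalcone 9. NaOAc in refluxing EtOH gives racemic 7-methoxy-2-[7-(methoxymethoxy)-2,2-dimethyl-2H-chromen-6-yl]-5-(3-methylbut-2-en-1-yloxy)chroman-4-one F1. Kinetic resolution by asymmetric transfer hydrogenation with RuCl(p-cymene)[(R,R)-TsDPEN] and HCO2H/Et3N in EtOAc at rt, run to about 55% conversion, reduces the 2R enantiomer to the cis alcohol (2R,4R)-7-methoxy-2-[7-(methoxymethoxy)-2,2-dimethyl-2H-chromen-6-yl]-5-(3-methylbut-2-en-1-yloxy)chroman-4-ol F2. The unreacted 2S ketone is recovered by chromatography (at most 50%), and the route is rejoined at 10.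

Step 7 (Claisen–Cope and MOM removal). The risks are the ortho product (6-(1,1-dimethylallyl) isomer) and partial racemisation of the electron-rich benzylic C2–O bond under Lewis or Brønsted acid. The fallback puts the prenyl group on carbon before the stereocentre exists and sets out from ketone 6.
- C-prenylation with prenyl bromide and DBU in THF gives 1-[2,6-dihydroxy-4-methoxy-3-(3-methylbut-2-en-1-yl)phenyl]ethan-1-one F3 (one regioisomer by symmetry).
- MOMCl (1.1 equiv) and i-Pr2NEt in CH2Cl2 at 0 °C cap the less hindered OH remote from the prenyl group, giving 1-[2-hydroxy-4-methoxy-6-(methoxymethoxy)-3-(3-methylbut-2-en-1-yl)phenyl]ethan-1-one F4.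
- Claisen–Schmidt condensation with aldehyde 5 (KOH, EtOH) gives (2E)-1-[2-hydroxy-4-methoxy-6-(methoxymethoxy)-3-(3-methylbut-2-en-1-yl)phenyl]-3-[7-(methoxymethoxy)-2,2-dimethyl-2H-chromen-6-yl]prop-2-en-1-one F5.
- Cyclisation with BIMP-1 (of the handedness that delivers 2S) as in step 6 gives (2S)-7-methoxy-5-(methoxymethoxy)-2-[7-(methoxymethoxy)-2,2-dimethyl-2H-chromen-6-yl]-8-(3-methylbut-2-en-1-yl)-2,3-dihydro-4H-chromen-4-one F6.
- 3 M HCl/MeOH at 40 °C removes both MOM groups, and the route is rejoined at 13.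

Step 3 (regiochemistry of the propargyl Claisen). The risk is a large share of the angular chromene from shift to C3. The fallback fixes the position with a halogen and sets out from aldehyde 1.
- Br2 in AcOH gives 5-bromo-2,4-dihydroxybenzaldehyde F7.
- Heck coupling with 2-methylbut-3-en-2-ol (Pd(OAc)2, P(o-tol)3, Et3N, DMF, 100 °C) gives 2,4-dihydroxy-5-[(1E)-3-hydroxy-3-methylbut-1-en-1-yl]benzaldehyde F8.
- PPTS (cat.) in toluene at 80 °C closes the pyran ring onto the only ortho oxygen by cyclodehydration, giving 7-hydroxy-2,2-dimethyl-2H-chromene-6-carbaldehyde F9.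
- NaH and MOMCl in DMF then cap the phenol, and the route is rejoined at 5.

**Further compounds**
F1 | step 6 | racemic 7-methoxy-2-[7-(methoxymethoxy)-2,2-dimethyl-2H-chromen-6-yl]-5-(3-methylbut-2-en-1-yloxy)chroman-4-one | COc1cc(OCC=C(C)C)c2c(c1)OC(c1cc3c(cc1OCOC)OC(C)(C)C=C3)CC2=O
F2 | step 6 | (2R,4R)-7-methoxy-2-[7-(methoxymethoxy)-2,2-dimethyl-2H-chromen-6-yl]-5-(3-methylbut-2-en-1-yloxy)chroman-4-ol | COc1cc(OCC=C(C)C)c2c(c1)O[C@@H](c1cc3c(cc1OCOC)OC(C)(C)C=C3)C[C@H]2O
F3 | step 7 | 1-[2,6-dihydroxy-4-methoxy-3-(3-methylbut-2-en-1-yl)phenyl]ethan-1-one | CC(=O)c1c(O)cc(OC)c(CC=C(C)C)c1O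
F4 | step 7 | 1-[2-hydroxy-4-methoxy-6-(methoxymethoxy)-3-(3-methylbut-2-en-1-yl)phenyl]ethan-1-one | CC(=O)c1c(OCOC)cc(OC)c(CC=C(C)C)c1O
F5 | step 7 | (2E)-1-[2-hydroxy-4-methoxy-6-(methoxymethoxy)-3-(3-methylbut-2-en-1-yl)phenyl]-3-[7-(methoxymethoxy)-2,2-dimethyl-2H-chromen-6-yl]prop-2-en-1-one | COc1cc(OCOC)c(C(=O)/C=C/c2cc3C=CC(C)(C)Oc3cc2OCOC)c(O)c1CC=C(C)C
F6 | step 7 | (2S)-7-methoxy-5-(methoxymethoxy)-2-[7-(methoxymethoxy)-2,2-dimethyl-2H-chromen-6-yl]-8-(3-methylbut-2-en-1-yl)-2,3-dihydro-4H-chromen-4-one | COc1cc(OCOC)c2c(c1CC=C(C)C)O[C@H](c1cc3c(cc1OCOC)OC(C)(C)C=C3)CC2=O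
F7 | step 3 | 5-bromo-2,4-dihydroxybenzaldehyde | O=Cc1cc(Br)c(O)cc1O
F8 | step 3 | 2,4-dihydroxy-5-[(1E)-3-hydroxy-3-methylbut-1-en-1-yl]benzaldehyde | O=Cc1cc(/C=C/C(C)(C)O)c(O)cc1O
F9 | step 3 | 7-hydroxy-2,2-dimethyl-2H-chromene-6-carbaldehyde | O=Cc1cc2C=CC(C)(C)Oc2cc1O
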